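**Plan** (germacrane numbering: C6/C7 lactone carbons, C8 ester carbinol, C1 hydroperoxy carbon, C14 on C10, C15 on C4)
1. Cuts: C1–OOH with C10=C14 goes back to an E-C1=C10 olefin (ene reaction). The O8 and O15 esters are removed next. Then C7–C11 and C6–O are cut together, which gives a ten-membered triene and 2-bromoacrylic acid.
2. Enabling feature: the lactone carbinol C6 is allylic to C4=C5 and vicinal to C7. C7–C6–C5=C4 of the ten-membered ring is therefore the retron of a 1,2-carbo-oxygenation of the ring diene C4=C5–C6=C7 through a C4–C5–C6 π-allylpalladium.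
3. Forward: a linear C12 chain is built (allenylboration, carboalumination/oxirane, phosphonate alkylation, HWE). RCM closes the carbocycle at C6=C7. Pd annulation then builds the α-methylene-γ-lactone, followed by the C8 ester, the C15 acetate and the photooxygenation.
4. Stereocentres: C8 comes from catalytic asymmetric allenylboration, C6 and C7 from C8 in the annulation, C3′ from a chiral-pool dioxolane ester, and C1 from peripheral singlet-oxygen attack.
5. Olefin geometry: E-C1=C10 comes from syn-methylalumination, C4=C5 (C3 cis to C6) from the HWE reaction, and Z-C6=C7 from ring-size control in the RCM.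

Key step: step 11

Remark: the facial sense of (S)-TRIP in step 1 is assumed to follow that known for other enals ((R)-acid attacks the Re face, so (S)-acid attacks the Si face).

Step 1
Reactants: 1 acrolein; 2 allenylboronic acid pinacol ester
Product: 4 (3S)-hex-1-en-5-yn-3-ol, via pinacol borate ester 3 (not isolated)
Conditions: (S)-TRIP (10 mol%), 4 Å MS, toluene, −20 °C; aq. work-up
Reagents that add atoms: none
Why: Chiral-phosphoric-acid-catalysed allenylboration (SE2′, closed six-membered transition state) gives only the homopropargylic 1,2-adduct, and (S)-TRIP exposes the Si face of acrolein, which sets C8 as S.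

Step 2
Reactants: 4 (3S)-hex-1-en-5-yn-3-ol
Product: 5 (3S)-3-(tert-butyldimethylsilyloxy)hex-1-en-5-yne
Conditions: TBSCl, imidazole, CH2Cl2, 0 °C to rt
Reagents that add atoms: tert-butyldimethylsilyl chloride, CC(C)(C)[Si](C)(C)Cl
Why: Standard silyl ether formation masks the carbinol against Me3Al, n-BuLi, NaH and the iodination reagent.

Step 3
Reactants: 5 (3S)-3-(tert-butyldimethylsilyloxy)hex-1-en-5-yne; 6 ethylene oxide
Product: 9 (3E,6S)-6-(tert-butyldimethylsilyloxy)-4-methylocta-3,7-dien-1-ol, via alkenyldimethylalane 7 (not isolated), via lithium alkenylalanate 8 (not isolated)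
Conditions: Me3Al, Cp2ZrCl2 (20 mol%), CH2Cl2, 0 °C to rt; volatiles removed; n-BuLi, hexane, 0 °C; 6, THF, −30 °C to rt; aq. work-up
Reagents that add atoms: trimethylaluminium, C[Al](C)C
Why: Negishi Zr-catalysed syn-methylalumination of the terminal alkyne (far faster than of the hindered vinyl group) fixes the E-C1=C10 geometry, and the derived alanate opens ethylene oxide with retention at the sp2 carbon to add C2–C3.

Step 4
Reactants: 9 (3E,6S)-6-(tert-butyldimethylsilyloxy)-4-methylocta-3,7-dien-1-ol
Product: 10 (3S,5E)-3-(tert-butyldimethylsilyloxy)-8-iodo-5-methylocta-1,5-diene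
Conditions: I2, PPh3, imidazole, CH2Cl2, 0 °C
Reagents that add atoms: iodine, II
Why: Appel-type iodination of the primary alcohol runs under buffered neutral conditions that leave the silyl ether and both olefins untouched.

Step 5
Reactants: 10 (3S,5E)-3-(tert-butyldimethylsilyloxy)-8-iodo-5-methylocta-1,5-diene; 11 triethyl phosphonoacetate
Product: 12 ethyl (5E,8S)-8-(tert-butyldimethylsilyloxy)-2-(diethoxyphosphoryl)-6-methyldeca-5,9-dienoate (epimers at C2)
Conditions: NaH, 11, THF/DMF, 0 to 55 °C
Reagents that add atoms: none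
Why: SN2 alkylation of the soft phosphonoacetate carbanion with the primary homoallylic iodide forms C3–C4, and the new centre arises as a mixture of epimers that is erased in step 6.

Step 6
Reactants: 12 ethyl (5E,8S)-8-(tert-butyldimethylsilyloxy)-2-(diethoxyphosphoryl)-6-methyldeca-5,9-dienoate; 13 (E)-crotonaldehyde
Product: 14 ethyl (2E,4E)-2-[(3E,6S)-6-(tert-butyldimethylsilyloxy)-4-methylocta-3,7-dienyl]hexa-2,4-dienoate
Conditions: NaH, THF, 0 °C; 13, 0 °C to rt
Reagents that add atoms: none
Why: Horner–Wadsworth–Emmons olefination of an α-alkylphosphonoacetate places the aldehyde-derived C6 trans to the ester carbon (C15) and cis to C3, which is the C4=C5 geometry of the target, and the methyl cap keeps the metathesis catalyst off this terminus in step 8.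

Step 7
Reactants: 14 ethyl (2E,4E)-2-[(3E,6S)-6-(tert-butyldimethylsilyloxy)-4-methylocta-3,7-dienyl]hexa-2,4-dienoate
Product: 15 ethyl (2E,4E)-2-[(3E,6S)-6-hydroxy-4-methylocta-3,7-dienyl]hexa-2,4-dienoate
Conditions: HF·pyridine, pyridine/THF, 0 °C to rt
Reagents that add atoms: none
Why: Fluoride-induced Si–O cleavage frees the allylic hydroxyl, which accelerates metathesis at the neighbouring vinyl group and is needed unprotected in step 11.

Step 8
Reactants: 15 ethyl (2E,4E)-2-[(3E,6S)-6-hydroxy-4-methylocta-3,7-dienyl]hexa-2,4-dienoate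
Product: 16 ethyl (1E,3Z,5S,7E)-5-hydroxy-7-methylcyclodeca-1,3,7-triene-1-carboxylate (ring C3 and C6 cis on C4=C5; Z-C6=C7; E-C1=C10)
Conditions: Hoveyda–Grubbs II (2 × 5 mol%), 1,4-benzoquinone (20 mol%), toluene (1 mM), 70 °C, Ar sparge
Reagents that add atoms: none
Why: Ene–diene ring-closing metathesis starts at the unhindered C7 vinyl group next to the free carbinol and ends on the γ,δ-bond of the electron-poor dienoate with loss of propene, the trisubstituted C1=C10 and C4=C5 bonds stay spectators as in known germacrane-type closures, and under reversible conditions the less strained ring-cis (Z) C6=C7 isomer should prevail.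

Step 9
Reactants: 16 ethyl (1E,3Z,5S,7E)-5-hydroxy-7-methylcyclodeca-1,3,7-triene-1-carboxylate
Product: 17 (1S,2Z,4E,8E)-5-(hydroxymethyl)-9-methylcyclodeca-2,4,8-trien-1-ol
Conditions: DIBAL-H (3.5 equiv), CH2Cl2, −78 °C; Rochelle salt
Reagents that add atoms: none
Why: DIBAL-H 1,2-reduction of the conjugated ester gives the primary allylic alcohol (C15) without touching the triene.

Step 10
Reactants: 17 (1S,2Z,4E,8E)-5-(hydroxymethyl)-9-methylcyclodeca-2,4,8-trien-1-ol
Product: 18 (1S,2Z,4E,8E)-5-[(tert-butyldimethylsilyloxy)methyl]-9-methylcyclodeca-2,4,8-trien-1-ol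
Conditions: TBSCl (1.05 equiv), imidazole, CH2Cl2, −20 to 0 °C
Reagents that add atoms: tert-butyldimethylsilyl chloride, CC(C)(C)[Si](C)(C)Cl
Why: Kinetic silylation discriminates the unhindered primary allylic hydroxyl from the secondary C8 carbinol, so that O15 can neither ionise nor add in step 11 while O8 stays free.

Step 11
Reactants: 18 (1S,2Z,4E,8E)-5-[(tert-butyldimethylsilyloxy)methyl]-9-methylcyclodeca-2,4,8-trien-1-ol; 19 2-bromoacrylic acid
Product: 20 (3aR,4S,6E,10E,11aS)-10-[(tert-butyldimethylsilyloxy)methyl]-4-hydroxy-6-methyl-3-methylidene-3a,4,5,8,9,11a-hexahydrocyclodeca[b]furan-2(3H)-one (6S,7R,8S; cis-fused 12,6-olide)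
Conditions: 19 (slow addition), Pd(OAc)2 (10 mol%), 1,1′-bis(di-tert-butylphosphino)ferrocene (12 mol%), Na2CO3, n-Bu4NCl, DMF, 60 °C
Reagents that add atoms: none
Why: Pd(0) adds oxidatively to the C–Br bond of the carboxylate of 19, the vinylpalladium carbopalladates the less substituted diene terminus in a syn sense (C11 to C7, Pd to C6) to give the C4–C5–C6 π-allylpalladium carboxylate, and C6–O bond formation releases Pd(0). The closest known reaction type is the Larock-type Pd-catalysed heteroannulation of 1,3-dienes, cyclic cis,cis-dienes included, by α-haloacrylic acids to α-alkylidene-γ-butyrolactones. The only ring closed, the γ-lactone, forms by 5-exo attack of the tethered carboxylate on the proximal allyl terminus C6, which leaves C4=C5 outside the new ring with C3 still anti on the allyl, so that its ring-cis geometry is kept. C7 is controlled by C8: A1,3 strain across the Z-C6=C7 bond holds H8 in the olefin plane, puts C9 and the ring body on one face and the small free hydroxyl on the exposed face, and addition from that peripheral face turns 8S into 7R. C6 is controlled by the tether: with C7 anti on the allyl, the three-atom link C11–C12–O reaches C6 only on the face that C11 occupies, so the lactone is cis-fused (6S). The step needs C7 over the fully substituted C4 (sterics), C6 over C4 in the C–O closure (five- against seven-membered ring), the diene over the isolated C1=C10 bond (no π-allyl stabilisation there), and no competing allyl ionisation, which is why O8 is a free hydroxyl and O15 a silyl ether instead of esters at this stage.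

Step 12
Reactants: 21 methyl (4S)-2,2-dimethyl-1,3-dioxolane-4-carboxylate
Product: 23 (4R)-4-ethynyl-2,2-dimethyl-1,3-dioxolane, via dioxolane carbaldehyde 22 (not isolated)
Conditions: DIBAL-H (1.05 equiv), CH2Cl2, −78 °C; then MeOH, K2CO3, Ohira–Bestmann reagent, −78 °C to rt
Reagents that add atoms: dimethyl (1-diazo-2-oxopropyl)phosphonate, CC(=O)C(=[N+]=[N-])P(=O)(OC)OC
Why: Partial ester reduction followed in the same flask by Ohira–Bestmann (Seyferth–Gilbert) homologation gives the terminal alkyne under conditions known to preserve the α-alkoxy stereocentre, which becomes C3′.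

Step 13
Reactants: 23 (4R)-4-ethynyl-2,2-dimethyl-1,3-dioxolane
Product: 24 methyl 2-[(4R)-2,2-dimethyl-1,3-dioxolan-4-yl]prop-2-enoate
Conditions: Pd(OAc)2 (2 mol%), 2-(diphenylphosphino)pyridine (8 mol%), MsOH (4 mol%), CO (20 bar), MeOH (5 equiv), CH2Cl2, 45 °C
Reagents that add atoms: carbon monoxide, [C-]#[O+]; methanol, CO
Why: Markovnikov Pd/2-pyridylphosphine-catalysed hydromethoxycarbonylation of a terminal alkyne (Reppe-type carbonylation) delivers the branched 2-substituted acrylate and does not touch the stereocentre.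

Step 14
Reactants: 24 methyl 2-[(4R)-2,2-dimethyl-1,3-dioxolan-4-yl]prop-2-enoate
Product: 25 2-[(4R)-2,2-dimethyl-1,3-dioxolan-4-yl]prop-2-enoic acid
Conditions: LiOH, THF/H2O, 0 °C; then aq. HCl to pH 4, 0 °C
Reagents that add atoms: lithium hydroxide, [Li+].[OH-]
Why: Saponification of the methyl ester at low temperature and mild acidification gives the free acid without loss of the acetonide.

Step 15
Reactants: 20 hydroxy lactone (6S,7R,8S); 25 2-[(4R)-2,2-dimethyl-1,3-dioxolan-4-yl]prop-2-enoic acid
Product: 27 8-O-{2-[(4R)-2,2-dimethyl-1,3-dioxolan-4-yl]acryloyl} derivative of 20, via mixed trichlorobenzoic anhydride 26 (not isolated)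
Conditions: 25, 2,4,6-Cl3C6H2COCl, Et3N, toluene, rt; then 20, DMAP, toluene, rt
Reagents that add atoms: none
Why: Yamaguchi esterification through the mixed anhydride acylates the hindered secondary C8 hydroxyl with retention at C8 and C3′.

Step 16
Reactants: 27 8-O-acyl 15-O-TBS lactone
Product: 29 15-acetate of the 8-O-acyl lactone (side-chain acetonide intact), via C15 alcohol 28 (not isolated)
Conditions: Et3N·3HF, MeCN, rt; then Et3N, Ac2O, DMAP (cat.), 0 °C
Reagents that add atoms: acetic anhydride, CC(=O)OC(C)=O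
Why: Buffered fluoride removes the primary allylic TBS group without touching acetonide, esters or Michael acceptors, and DMAP-catalysed acetylation in the same flask installs the C15 acetate.

Step 17
Reactants: 29 15-acetate acetonide
Product: 30 (6S,7R,8S,3′R)-15-acetoxy-8-(3,4-dihydroxy-2-methylidenebutanoyloxy)germacra-1(10)E,4,11(13)-trien-12,6-olide
Conditions: AcOH/H2O 4:1, 35 °C
Reagents that add atoms: none
Why: Mild acid hydrolysis of the terminal acetonide frees the 3′,4′-diol, and because C4=C5 is deactivated by its two allylic acyloxy groups, transannular cyclisation of the 1,5-diene is not expected in aqueous acetic acid.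

Step 18
Reactants: 30 1(10)-ene diol
Product: 31 target, (1R,6S,7R,8S,3′R)-15-acetoxy-8-(3,4-dihydroxy-2-methylidenebutanoyloxy)-1-hydroperoxygermacra-4,10(14),11(13)-trien-12,6-olide
Conditions: O2, methylene blue (1 mol%), CH2Cl2/MeCN, visible-light LED, 0 °C
Reagents that add atoms: dioxygen, O=O
Why: The Schenck ene reaction of singlet oxygen occurs only at the electron-rich trisubstituted C1=C10 bond (both acrylate-type olefins and the doubly acyloxy-flanked C4=C5 are deactivated), takes H from the freely rotating C14 methyl on the more substituted side of the E-olefin (cis effect) so that O binds to C1 and the double bond moves to C10=C14, and attacks the peripheral face of the conformer that holds C14 on the β face away from the 8α-ester, which sets C1 as R.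

**Compound list**
1 | acrolein | C=CC=O | starting material
2 | allenylboronic acid pinacol ester | C=C=CB1OC(C)(C)C(C)(C)O1 | starting material
3 | pinacol borate ester of 4 | C#CC[C@H](OB1OC(C)(C)C(C)(C)O1)C=C | intermediate
4 | (3S)-hex-1-en-5-yn-3-ol | C#CC[C@H](O)C=C | intermediate
5 | (3S)-3-(tert-butyldimethylsilyloxy)hex-1-en-5-yne | C#CC[C@H](O[Si](C)(C)C(C)(C)C)C=C | intermediate
6 | ethylene oxide | C1CO1 | starting material
7 | (E)-alkenyldimethylalane from 5 | C[Al](C)/C=C(C)/C[C@H](O[Si](C)(C)C(C)(C)C)C=C | intermediate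
8 | lithium n-butyl(alkenyl)dimethylalanate | [Li+].CCCC[Al-](C)(C)/C=C(C)/C[C@H](O[Si](C)(C)C(C)(C)C)C=C | intermediate
9 | (3E,6S)-6-(tert-butyldimethylsilyloxy)-4-methylocta-3,7-dien-1-ol | OCC/C=C(C)/C[C@H](O[Si](C)(C)C(C)(C)C)C=C | intermediate
10 | (3S,5E)-3-(tert-butyldimethylsilyloxy)-8-iodo-5-methylocta-1,5-diene | ICC/C=C(C)/C[C@H](O[Si](C)(C)C(C)(C)C)C=C | intermediate
11 | triethyl phosphonoacetate | CCOC(=O)CP(=O)(OCC)OCC | starting material
12 | ethyl (5E,8S)-8-(tert-butyldimethylsilyloxy)-2-(diethoxyphosphoryl)-6-methyldeca-5,9-dienoate | CCOC(=O)C(CC/C=C(C)/C[C@H](O[Si](C)(C)C(C)(C)C)C=C)P(=O)(OCC)OCC | intermediate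
13 | (E)-crotonaldehyde | C/C=C/C=O | starting material
14 | ethyl (2E,4E)-2-[(3E,6S)-6-(tert-butyldimethylsilyloxy)-4-methylocta-3,7-dienyl]hexa-2,4-dienoate | CCOC(=O)/C(CC/C=C(C)/C[C@H](O[Si](C)(C)C(C)(C)C)C=C)=C/C=C/C | intermediate
15 | ethyl (2E,4E)-2-[(3E,6S)-6-hydroxy-4-methylocta-3,7-dienyl]hexa-2,4-dienoate | CCOC(=O)/C(CC/C=C(C)/C[C@H](O)C=C)=C/C=C/C | intermediate
16 | ethyl (1E,3Z,5S,7E)-5-hydroxy-7-methylcyclodeca-1,3,7-triene-1-carboxylate | O[C@@H]1/C=C\C=C(\C(=O)OCC)CC/C=C(C)/C1 | intermediate
17 | (1S,2Z,4E,8E)-5-(hydroxymethyl)-9-methylcyclodeca-2,4,8-trien-1-ol | O[C@@H]1/C=C\C=C(\CO)CC/C=C(C)/C1 | intermediate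
18 | (1S,2Z,4E,8E)-5-[(tert-butyldimethylsilyloxy)methyl]-9-methylcyclodeca-2,4,8-trien-1-ol | O[C@@H]1/C=C\C=C(\CO[Si](C)(C)C(C)(C)C)CC/C=C(C)/C1 | intermediate
19 | 2-bromoacrylic acid | C=C(Br)C(=O)O | starting material
20 | (6S,7R,8S)-15-(tert-butyldimethylsilyloxy)-8-hydroxygermacra-1(10)E,4,11(13)-trien-12,6-olide | C=C1C(=O)O[C@H]2/C=C(/CO[Si](C)(C)C(C)(C)C)CC/C=C(C)/C[C@H](O)[C@@H]12 | intermediate
21 | methyl (4S)-2,2-dimethyl-1,3-dioxolane-4-carboxylate | COC(=O)[C@@H]1COC(C)(C)O1 | starting material
22 | (4S)-2,2-dimethyl-1,3-dioxolane-4-carbaldehyde | O=C[C@@H]1COC(C)(C)O1 | intermediate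
23 | (4R)-4-ethynyl-2,2-dimethyl-1,3-dioxolane | C#C[C@@H]1COC(C)(C)O1 | intermediate
24 | methyl 2-[(4R)-2,2-dimethyl-1,3-dioxolan-4-yl]prop-2-enoate | C=C(C(=O)OC)[C@@H]1COC(C)(C)O1 | intermediate
25 | 2-[(4R)-2,2-dimethyl-1,3-dioxolan-4-yl]prop-2-enoic acid | C=C(C(=O)O)[C@@H]1COC(C)(C)O1 | intermediate
26 | mixed anhydride of 25 and 2,4,6-trichlorobenzoic acid | C=C(C(=O)OC(=O)c1c(Cl)cc(Cl)cc1Cl)[C@@H]2COC(C)(C)O2 | intermediate
27 | 8-O-acyl (acetonide) 15-O-TBS lactone | C=C1C(=O)O[C@H]2/C=C(/CO[Si](C)(C)C(C)(C)C)CC/C=C(C)/C[C@H](OC(=O)C(=C)[C@@H]3COC(C)(C)O3)[C@@H]12 | intermediate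
28 | 8-O-acyl (acetonide) 15-alcohol | C=C1C(=O)O[C@H]2/C=C(/CO)CC/C=C(C)/C[C@H](OC(=O)C(=C)[C@@H]3COC(C)(C)O3)[C@@H]12 | intermediate
29 | 8-O-acyl (acetonide) 15-acetate | C=C1C(=O)O[C@H]2/C=C(/COC(C)=O)CC/C=C(C)/C[C@H](OC(=O)C(=C)[C@@H]3COC(C)(C)O3)[C@@H]12 | intermediate
30 | 1(10)-ene diol precursor | C=C1C(=O)O[C@H]2/C=C(/COC(C)=O)CC/C=C(C)/C[C@H](OC(=O)C(=C)[C@@H](O)CO)[C@@H]12 | intermediate
31 | CNP0307408.1 | C=C1C(=O)O[C@H]2/C=C(/COC(C)=O)CC[C@@H](OO)C(=C)C[C@H](OC(=O)C(=C)[C@@H](O)CO)[C@@H]12 | target

**Totals**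
Total step count: 18. Longest linear sequence: 15 steps (1–11, 15–18).

**Steps most likely to fail**

Step 8. Ring strain may slow the closure so far that other processes take over. These are oligomerisation, formation of the 6E isomer, and loading of the catalyst on the dienoate end followed by six-membered ring closure onto C1=C10. The fallback makes the Z-C6=C7 bond first and closes the ring at C4=C5 by olefination. It sets out from 12. Z-selective cross-metathesis with (Z)-but-2-ene-1,4-diol on a ruthenium dithiolate catalyst would give the (Z)-allylic alcohol phosphonate F1. MnO2 oxidation would give the (Z)-enal phosphonate F2. An intramolecular Horner–Wadsworth–Emmons reaction under high dilution (K2CO3, 18-crown-6, toluene) would give the silyl-protected macrocyclic dienoate F3. HF·pyridine then rejoins the route at 16.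

Step 11. Insertion into the internal, allylically branched diene terminus may be slower than self-consumption of the bromoacrylate. β-Hydride loss from the π-allyl may drain material into trienes. Syn/anti isomerisation of the allyl or attack on the wrong face may erode the configuration at C6 and C7.

Step 18. Poor facial selectivity at C1 may result if the conformer with C14 on the α face reacts. Competing hydrogen abstraction from C2 may lower the share of the 1R hydroperoxide. The fallback sets C1 by substitution with inversion. It sets out from 29.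
- Photooxygenation under the conditions of step 18 gives the 1S hydroperoxide acetonide F4, which is separated.
- PPh3 reduces it to the 1S allylic alcohol F5.
- MsCl/Et3N at −60 °C gives the mesylate F6.
- Anhydrous H2O2 in ether at low temperature displaces the mesylate with inversion to give the 1R hydroperoxide acetonide F7.
- AcOH/H2O then arrives at 31.

**Further compounds**
F1 | step 8 | ethyl (5E,8S,9Z)-8-(tert-butyldimethylsilyloxy)-2-(diethoxyphosphoryl)-11-hydroxy-6-methylundeca-5,9-dienoate | CCOC(=O)C(CC/C=C(C)/C[C@H](O[Si](C)(C)C(C)(C)C)/C=C\CO)P(=O)(OCC)OCC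
F2 | step 8 | ethyl (5E,8S,9Z)-8-(tert-butyldimethylsilyloxy)-2-(diethoxyphosphoryl)-6-methyl-11-oxoundeca-5,9-dienoate | CCOC(=O)C(CC/C=C(C)/C[C@H](O[Si](C)(C)C(C)(C)C)/C=C\C=O)P(=O)(OCC)OCC
F3 | step 8 | ethyl (1E,3Z,5S,7E)-5-(tert-butyldimethylsilyloxy)-7-methylcyclodeca-1,3,7-triene-1-carboxylate | CC(C)(C)[Si](C)(C)O[C@@H]1/C=C\C=C(\C(=O)OCC)CC/C=C(C)/C1
F4 | step 18 | 1S hydroperoxide acetonide | C=C1C(=O)O[C@H]2/C=C(/COC(C)=O)CC[C@H](OO)C(=C)C[C@H](OC(=O)C(=C)[C@@H]3COC(C)(C)O3)[C@@H]12
F5 | step 18 | 1S allylic alcohol acetonide | C=C1C(=O)O[C@H]2/C=C(/COC(C)=O)CC[C@H](O)C(=C)C[C@H](OC(=O)C(=C)[C@@H]3COC(C)(C)O3)[C@@H]12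
F6 | step 18 | 1S mesylate acetonide | C=C1C(=O)O[C@H]2/C=C(/COC(C)=O)CC[C@H](OS(C)(=O)=O)C(=C)C[C@H](OC(=O)C(=C)[C@@H]3COC(C)(C)O3)[C@@H]12
F7 | step 18 | 1R hydroperoxide acetonide | C=C1C(=O)O[C@H]2/C=C(/COC(C)=O)CC[C@@H](OO)C(=C)C[C@H](OC(=O)C(=C)[C@@H]3COC(C)(C)O3)[C@@H]12
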